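**Strategy.** Ring A is disconnected at C3–C4. The key step is an intramolecular aldol reaction: the enolate of the 19,10-γ-lactone (nucleophilic C4) attacks a C3 aldehyde carried on a two-carbon arm (C1–C2) at C10. It exploits the lactone that bridges C4 and C10 and is cis-fused to ring B, so C3 can reach only the C4 face syn to C1. One operation closes ring A (C10, C1, C2, C3, C4, C5) and sets C3 and the quaternary C4. The precursor is the tetracyclic B/C/D lactone aldehyde, built from one bought stereocentre (C6) that relays C8, C9, C5 and C10, with ring D closed by a ketyl–alkyne cyclization.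

Key step: step 15

Remark: atoms carry gibberellin numbering (C7 carboxyl carbon on C6, C19 lactone carbonyl, C18 methyl, C17 methylene carbon); "upper face" is the face of ring B that carries H5, H9, C1, C7 and C15.
Assumption: (1S,2S)-4-oxocyclopentane-1,2-dicarboxylic acid is bought as the single enantiomer (the trans acid is a classically resolved commodity); the C4 centre made in step 5 is drawn as formed but is erased when C4 is planarized in step 15.

Step 1
Reactants: 1 (1S,2S)-4-oxocyclopentane-1,2-dicarboxylic acid
Product: 2 diallyl (1S,2S)-4-oxocyclopentane-1,2-dicarboxylate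
Conditions: allyl bromide, Cs2CO3, DMF, 0 → 25 °C
Reagents that add atoms: allyl bromide, C=CCBr
Why: Carboxylate O-alkylation (SN2) should give the diallyl ester without touching the trans stereocentres; both esters can later be removed together under neutral conditions.

Step 2
Reactants: 2 diallyl keto diester
Product: 3 diallyl (1S)-4-oxocyclopent-2-ene-1,2-dicarboxylate
Conditions: IBX, 4-methoxypyridine N-oxide, DMSO, 25 °C
Reagents that add atoms: none
Why: IBX α,β-dehydrogenation of the ketone should give the enone; the C2 symmetry of 2 makes both α-methylene groups equivalent, so one enone forms and the remaining sp3 ester carbon (future C6) keeps its S configuration.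

Step 3
Reactants: 4 but-3-en-2-one
Product: 5 2-(tert-butyldimethylsilyloxy)buta-1,3-diene
Conditions: TBSOTf, Et3N, Et2O, 0 °C
Reagents that add atoms: tert-butyldimethylsilyl trifluoromethanesulfonate, CC(C)(C)[Si](C)(C)OS(=O)(=O)C(F)(F)F
Why: Soft enolization and O-silylation of the methyl ketone should give the 2-silyloxydiene.

Step 4
Reactants: 3 enone diester; 5 silyloxydiene
Product: 6 cis-hydrindanone with C10 ketone, C12=C13 silyl enol ether and allyl esters on C8 and C6
Conditions: Me2AlCl (0.2 equiv), CH2Cl2, −78 °C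
Reagents that add atoms: none
Why: In this Lewis-acid-promoted Diels–Alder reaction the nucleophilic CH2 terminus next to the silyloxy carbon should bond to the enone β-carbon C8 (aluminium on the more basic ketone oxygen outweighs the ester), which puts the enol ether carbon C13 in a 1,3-relation to C8; suprafacial addition anti to the C6 ester sets C8 and C9, with the angular C15 ester cis to H9 and to C7.

Step 5
Reactants: 6 cis-hydrindanone; 7 ethyl (S)-2-{[(trifluoromethyl)sulfonyl]oxy}propanoate
Product: 9 C5-alkylated ketone carrying the ethyl propanoate arm (C4, C18, C19), via lithium enolate 8 (not isolated)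
Conditions: LiN(i-Pr)2, THF, −78 °C; then 7, DMPU, −78 → −30 °C
Reagents that add atoms: none
Why: Kinetic deprotonation at the less hindered C5 methylene and SN2 alkylation by the α-triflyloxy ester (inversion at C4) anti to the adjacent C6 ester should set C5 trans to C7, which is also the thermodynamic arrangement of this epimerizable centre.

Step 6
Reactants: 9 C5-alkylated ketone; 10 [2-(1,3-dioxolan-2-yl)ethyl]magnesium bromide
Product: 13 19,10-γ-lactone with the 2-(1,3-dioxolan-2-yl)ethyl arm (C1–C3) on C10, via organocerium reagent 11 (not isolated), via cerium alkoxide adduct 12 (not isolated)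
Conditions: 10, CeCl3, THF, −78 °C; then 9, −78 → 0 °C; aq NH4Cl
Reagents that add atoms: none
Why: Organocerium 1,2-addition to the enolizable ketone from the upper face, opposite the two flanking lower-face substituents (C4 arm on C5, C11 on C9), should set C10; the alkoxide is then cis to the propanoate arm and lactonizes by acyl substitution (5-exo-trig).

Step 7
Reactants: 13 lactone diallyl ester
Product: 14 lactone diacid (C7 and C15 carboxylic acids)
Conditions: Pd(PPh3)4 (5 mol %), pyrrolidine, CH2Cl2, 0 °C; pH 5 buffer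
Reagents that add atoms: none
Why: Tsuji–Trost deallylation through π-allylpalladium with an amine scavenger should free both acids under neutral conditions that spare the silyl enol ether, acetal and lactone.

Step 8
Reactants: 14 lactone diacid
Product: 16 C15 carboxylic acid with C7 2-(trimethylsilyl)ethyl ester, via cyclic anhydride 15 (not isolated)
Conditions: DCC, CH2Cl2, 0 → 25 °C; then Me3SiCH2CH2OH, DMAP, Et3N, 0 → 25 °C
Reagents that add atoms: 2-(trimethylsilyl)ethanol, C[Si](C)(C)CCO
Why: The cis-1,2-diacid should close to the cyclic anhydride, and DMAP-catalysed alcoholysis should attack the less hindered C7 carbonyl (on methine C6) rather than C15 (on quaternary C8), which differentiates the two carboxyl groups.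

Step 9
Reactants: 16 C15 acid; 17 ethynyltrimethylsilane
Product: 19 C15 ynone, via acid chloride 18 (not isolated)
Conditions: 1-chloro-N,N,2-trimethylpropenylamine, CH2Cl2, 0 °C; then 17, PdCl2(PPh3)2 (3 mol %), CuI (6 mol %), Et3N, THF, 25 °C
Reagents that add atoms: none
Why: Neutral acid chloride formation followed by Pd/Cu-catalysed acyl Sonogashira coupling should give the ynone chemoselectively in the presence of ester, lactone, acetal and silyl enol ether.

Step 10
Reactants: 19 ynone
Product: 20 C15 propargylic alcohol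
Conditions: Ru[(S,S)-TsDPEN](p-cymene) (2 mol %), i-PrOH, 25 °C
Reagents that add atoms: none
Why: Noyori asymmetric transfer hydrogenation of the ynone is reagent-controlled; the (S,S) catalyst should deliver hydride to the face that gives the carbinol configuration of C15 in the target (viewed with H away, OH → alkynyl → C8 runs anticlockwise).

Step 11
Reactants: 20 propargylic alcohol
Product: 21 15-O-tert-butyldimethylsilyl ether
Conditions: TBSCl, imidazole, DMAP (cat.), DMF, 40 °C
Reagents that add atoms: tert-butyldimethylsilyl chloride, CC(C)(C)[Si](C)(C)Cl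
Why: Lewis-acid-free silylation should protect the 15-hydroxyl, which could otherwise lactonize onto the C7 ester under the later basic steps.

Step 12
Reactants: 21 bis-silylated alkyne enol ether
Product: 22 C13 ketone with terminal alkyne
Conditions: Bu4NF (2.2 equiv), AcOH (2.2 equiv), THF, −20 → 0 °C
Reagents that add atoms: none
Why: Buffered fluoride should cleave the alkynyl C–Si bond and the silyl enol ether (protonation at C12 releases the C13 ketone) much faster than the hindered secondary silyl ether or the silylethyl ester.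

Step 13
Reactants: 22 keto alkyne
Product: 23 tetracyclic lactone acetal with ring D closed (13-hydroxy, 16-methylene)
Conditions: SmI2 (2.5 equiv), HMPA, t-BuOH, THF, 0 → 25 °C
Reagents that add atoms: none
Why: In this ketyl–alkyne radical cyclization (5-exo-dig) the C13 ketyl should add to C16 and the vinyl radical is reduced to the exocyclic methylene; the bridge forces the C13 configuration, and C15 is untouched.

Step 14
Reactants: 23 tetracyclic lactone acetal
Product: 24 lactone aldehyde (C3 aldehyde on the C1–C2 arm at C10)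
Conditions: PPTS, acetone/H2O (9:1), 50 °C
Reagents that add atoms: water, O
Why: Mild acid-catalysed acetal hydrolysis should release the aldehyde without ionizing the tertiary allylic 13-alcohol or cleaving the silyl ether.

Step 15
Reactants: 24 lactone aldehyde
Product: 25 15-O-tert-butyldimethylsilyl 2-(trimethylsilyl)ethyl ester of the target gibberellin (ring A closed)
Conditions: KOt-Bu (0.3 equiv), 18-crown-6 (0.3 equiv), t-BuOH/THF (1:10), 3 mM, −30 → 0 °C; AcOH, −30 °C
Reagents that add atoms: none
Why: Catalytic alkoxide sets up the proton-transfer equilibria and the lactone enolate (C4) adds to the C3 aldehyde; the closest known reaction type is the intramolecular aldol addition of an ester enolate to a tethered aldehyde, the forward direction of the base-induced retro-aldol opening known for 3-hydroxy 19,10-lactones of this family. Ring A closes in a 6-(enolexo)-exo-trig mode. C4 is controlled by the lactone: it is cis-fused to ring B and C3 is tethered to C10 on the upper face, so the new bond forms syn to C1 and the methyl group is forced to the lower face. C3 is controlled by an open, antiperiplanar transition state of the crown-ether-separated potassium enolate, in which the aldehyde oxygen points away from the enolate oxygen (anti to C19) and becomes the axial 3β-hydroxyl. The step needs site selectivity (C4 over the C6–H of the C7 ester and over the unproductive aldehyde enolate) and kinetic control (retro-aldol equilibration would favour the equatorial 3α-alcohol). The higher acidity of the lactone C–H relative to the ester C–H, high dilution against aldehyde self-condensation, substoichiometric base and a cold acidic quench should secure these.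

Step 16
Reactants: 25 protected target gibberellin
Product: 26 target gibberellin (number 72 of the A series)
Conditions: Bu4NF (4 equiv), THF, 0 → 25 °C; aq NH4Cl
Reagents that add atoms: none
Why: Fluoride should fragment the 2-(trimethylsilyl)ethyl ester (loss of ethene) before it cleaves the hindered 15-silyl ether, so the 15-oxygen is freed next to a carboxylate that cannot lactonize.

**Compound list**

1 | (1S,2S)-4-oxocyclopentane-1,2-dicarboxylic acid (trans) | O=C1C[C@H](C(=O)O)[C@@H](C(=O)O)C1 | starting material
2 | diallyl (1S,2S)-4-oxocyclopentane-1,2-dicarboxylate | O=C1C[C@H](C(=O)OCC=C)[C@@H](C(=O)OCC=C)C1 | intermediate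
3 | diallyl (1S)-4-oxocyclopent-2-ene-1,2-dicarboxylate (sp3 ester carbon = C6) | O=C1C=C(C(=O)OCC=C)[C@@H](C(=O)OCC=C)C1 | intermediate
4 | but-3-en-2-one | CC(=O)C=C | starting material
5 | 2-(tert-butyldimethylsilyloxy)buta-1,3-diene | C=CC(=C)O[Si](C)(C)C(C)(C)C | intermediate
6 | cis-fused B/C hydrindanone: C10 ketone, C12=C13 TBS enol ether, allyl esters on C8 (angular, C15) and C6 (C7), both cis to H9 | C=CCOC(=O)[C@]23CC(O[Si](C)(C)C(C)(C)C)=CC[C@H]2C(=O)C[C@@H]3C(=O)OCC=C | intermediate
7 | ethyl (S)-2-{[(trifluoromethyl)sulfonyl]oxy}propanoate | CCOC(=O)[C@H](C)OS(=O)(=O)C(F)(F)F | starting material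
8 | lithium C10(O)=C5 enolate of 6 | C=CCOC(=O)[C@]23CC(O[Si](C)(C)C(C)(C)C)=CC[C@H]2C(O[Li])=C[C@@H]3C(=O)OCC=C | intermediate
9 | 6 bearing at C5 the 1-ethoxy-1-oxopropan-2-yl arm (C4, C18, C19), trans to the C6 ester | C=CCOC(=O)[C@]23CC(O[Si](C)(C)C(C)(C)C)=CC[C@H]2C(=O)[C@@H]([C@H](C)C(=O)OCC)[C@@H]3C(=O)OCC=C | intermediate
10 | [2-(1,3-dioxolan-2-yl)ethyl]magnesium bromide | Br[Mg]CCC1OCCO1 | starting material
11 | [2-(1,3-dioxolan-2-yl)ethyl]cerium dichloride | Cl[Ce](Cl)CCC1OCCO1 | intermediate
12 | C10 tertiary carbinol adduct of 9 (formed as its cerium alkoxide; hydroxyl on the lower face) | C=CCOC(=O)[C@]23CC(O[Si](C)(C)C(C)(C)C)=CC[C@H]2[C@](O)(CCC4OCCO4)[C@@H]([C@H](C)C(=O)OCC)[C@@H]3C(=O)OCC=C | intermediate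
13 | 19,10-γ-lactone with 2-(1,3-dioxolan-2-yl)ethyl on C10; diallyl ester, C12=C13 TBS enol ether | C=CCOC(=O)[C@]23CC(O[Si](C)(C)C(C)(C)C)=CC[C@H]2[C@@]1(CCC4OCCO4)OC(=O)[C@@H](C)[C@H]1[C@@H]3C(=O)OCC=C | intermediate
14 | lactone diacid (free C7 and C15 acids) | OC(=O)[C@]23CC(O[Si](C)(C)C(C)(C)C)=CC[C@H]2[C@@]1(CCC4OCCO4)OC(=O)[C@@H](C)[C@H]1[C@@H]3C(=O)O | intermediate
15 | cyclic C7/C15 anhydride of 14 | O=C5[C@]23CC(O[Si](C)(C)C(C)(C)C)=CC[C@H]2[C@@]1(CCC4OCCO4)OC(=O)[C@@H](C)[C@H]1[C@@H]3C(=O)O5 | intermediate
16 | C15 carboxylic acid, C7 2-(trimethylsilyl)ethyl ester | OC(=O)[C@]23CC(O[Si](C)(C)C(C)(C)C)=CC[C@H]2[C@@]1(CCC4OCCO4)OC(=O)[C@@H](C)[C@H]1[C@@H]3C(=O)OCC[Si](C)(C)C | intermediate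
17 | ethynyltrimethylsilane | C#C[Si](C)(C)C | starting material
18 | C15 acid chloride of 16 | ClC(=O)[C@]23CC(O[Si](C)(C)C(C)(C)C)=CC[C@H]2[C@@]1(CCC4OCCO4)OC(=O)[C@@H](C)[C@H]1[C@@H]3C(=O)OCC[Si](C)(C)C | intermediate
19 | C15 ynone (C8–CO–C≡C–SiMe3) | C[Si](C)(C)C#CC(=O)[C@]23CC(O[Si](C)(C)C(C)(C)C)=CC[C@H]2[C@@]1(CCC4OCCO4)OC(=O)[C@@H](C)[C@H]1[C@@H]3C(=O)OCC[Si](C)(C)C | intermediate
20 | C15 propargylic alcohol (15-hydroxyl as in the target) | C[Si](C)(C)C#C[C@@H](O)[C@]23CC(O[Si](C)(C)C(C)(C)C)=CC[C@H]2[C@@]1(CCC4OCCO4)OC(=O)[C@@H](C)[C@H]1[C@@H]3C(=O)OCC[Si](C)(C)C | intermediate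
21 | 15-O-TBS ether of 20 | C[Si](C)(C)C#C[C@@H](O[Si](C)(C)C(C)(C)C)[C@]23CC(O[Si](C)(C)C(C)(C)C)=CC[C@H]2[C@@]1(CCC4OCCO4)OC(=O)[C@@H](C)[C@H]1[C@@H]3C(=O)OCC[Si](C)(C)C | intermediate
22 | C13 ketone with terminal alkyne (15-O-TBS, C7 silylethyl ester, lactone, dioxolane) | C#C[C@@H](O[Si](C)(C)C(C)(C)C)[C@]23CC(=O)CC[C@H]2[C@@]1(CCC4OCCO4)OC(=O)[C@@H](C)[C@H]1[C@@H]3C(=O)OCC[Si](C)(C)C | intermediate
23 | tetracyclic lactone acetal: ring D closed, 13-hydroxy, 16-methylene, 15-O-TBS | C=C1[C@@H](O[Si](C)(C)C(C)(C)C)[C@]23C[C@@]1(O)CC[C@H]2[C@@]4(CCC5OCCO5)OC(=O)[C@@H](C)[C@H]4[C@@H]3C(=O)OCC[Si](C)(C)C | intermediate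
24 | lactone aldehyde (3-oxopropyl arm on C10) | C=C1[C@@H](O[Si](C)(C)C(C)(C)C)[C@]23C[C@@]1(O)CC[C@H]2[C@@]4(CCC=O)OC(=O)[C@@H](C)[C@H]4[C@@H]3C(=O)OCC[Si](C)(C)C | intermediate
25 | 15-O-TBS 2-(trimethylsilyl)ethyl ester of the target gibberellin | C=C1[C@@H](O[Si](C)(C)C(C)(C)C)[C@]23C[C@@]1(O)CC[C@H]2[C@@]12CC[C@H](O)[C@@](C)(C(=O)O1)[C@H]2[C@@H]3C(=O)OCC[Si](C)(C)C | intermediate
26 | target gibberellin (number 72 of the A series): (15S)-3β,13,15-trihydroxy-16-methylene 19,10-γ-lactone 7-carboxylic acid of the gibberellane skeleton | C=C1[C@@H](O)[C@]23C[C@@]1(O)CC[C@H]2[C@@]12CC[C@H](O)[C@@](C)(C(=O)O1)[C@H]2[C@@H]3C(=O)O | target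

**Step count.** Total: 16 steps. Longest linear sequence: 15 steps (steps 1, 2 and 4–16 from acid 1; step 3 is a one-step branch).

**Steps most likely to fail**

Step 15. The aldol may drift to the equatorial 3α-alcohol through retro-aldol equilibration or a cation-bridged transition state, and the aldehyde enolate may self-condense. The fallback sets out from 24 and sets C3 by hydride delivery instead of by the aldol. The aldol is run under equilibrating conditions (KOt-Bu, t-BuOH, 25 °C) to give the 3α-hydroxy epimer F1. Dess–Martin periodinane (NaHCO3, CH2Cl2) should oxidize it to the 3-ketone F2. K[BH(s-Bu)3] (THF, −78 °C) should then attack the ketone from the equatorial direction and give the axial 3β-alcohol, returning to the route at 25.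

Step 5. The basic ketone enolate may eliminate the secondary triflate by β-elimination or simply exchange protons instead of C-alkylating. The fallback sets out from 6 and builds C4 in two stages. Alkylation of the same enolate with ethyl bromoacetate, a primary electrophile, should give keto ester F3. The organocerium addition and lactonization of step 6 should then give the nor-methyl lactone F4. Enolization with LiN(i-Pr)2 and methylation with MeI should occur on the upper face, anti to C6, giving the 4-epimer F5. A second enolization and kinetic protonation from the same upper face (AcOH, −78 °C) should return to the route at 13.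

Step 6. The ketone is flanked on both sides, so enolization or poor facial discrimination may outrun addition of the sp3 organocerium. The fallback sets out from 9 and uses a slimmer sp nucleophile. The cerium acetylide of 2-ethynyl-1,3-dioxolane (n-BuLi, CeCl3, THF, −78 °C) should add and lactonize to the alkynyl lactone F6. Deallylation (Pd(PPh3)4, pyrrolidine) should give the alkynyl diacid F7. Hydrogenation of the alkyne (H2, RhCl(PPh3)3, benzene/EtOH) should return to the route at 14.

Further compounds
F1 | step 15 | 3α-hydroxy epimer of 25 | C=C1[C@@H](O[Si](C)(C)C(C)(C)C)[C@]23C[C@@]1(O)CC[C@H]2[C@@]12CC[C@@H](O)[C@@](C)(C(=O)O1)[C@H]2[C@@H]3C(=O)OCC[Si](C)(C)C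
F2 | step 15 | 3-oxo analogue of 25 | C=C1[C@@H](O[Si](C)(C)C(C)(C)C)[C@]23C[C@@]1(O)CC[C@H]2[C@@]12CCC(=O)[C@@](C)(C(=O)O1)[C@H]2[C@@H]3C(=O)OCC[Si](C)(C)C
F3 | step 5 | 6 bearing a 2-ethoxy-2-oxoethyl group at C5, trans to the C6 ester | C=CCOC(=O)[C@]23CC(O[Si](C)(C)C(C)(C)C)=CC[C@H]2C(=O)[C@@H](CC(=O)OCC)[C@@H]3C(=O)OCC=C
F4 | step 5 | 18-nor analogue of 13 (C4 methylene lactone) | C=CCOC(=O)[C@]23CC(O[Si](C)(C)C(C)(C)C)=CC[C@H]2[C@@]1(CCC4OCCO4)OC(=O)C[C@H]1[C@@H]3C(=O)OCC=C
F5 | step 5 | C4 epimer of 13 (methyl on the upper face) | C=CCOC(=O)[C@]23CC(O[Si](C)(C)C(C)(C)C)=CC[C@H]2[C@@]1(CCC4OCCO4)OC(=O)[C@H](C)[C@H]1[C@@H]3C(=O)OCC=C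
F6 | step 6 | 1,2-didehydro analogue of 13 (C10 (1,3-dioxolan-2-yl)ethynyl lactone, diallyl ester) | C=CCOC(=O)[C@]23CC(O[Si](C)(C)C(C)(C)C)=CC[C@H]2[C@@]1(C#CC4OCCO4)OC(=O)[C@@H](C)[C@H]1[C@@H]3C(=O)OCC=C
F7 | step 6 | 1,2-didehydro analogue of 14 (alkynyl lactone diacid) | OC(=O)[C@]23CC(O[Si](C)(C)C(C)(C)C)=CC[C@H]2[C@@]1(C#CC4OCCO4)OC(=O)[C@@H](C)[C@H]1[C@@H]3C(=O)O
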